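The data were generated by integration with made-up constants, and the scatter is random.

Start from the ash run, where the coupling partner stands at 2.95 times the substrate. The fraction of substrate left falls to 25.5% by 10.0 min, which reads as a pseudo-first-order loss of 0.137 min⁻¹.

| flask | substrate | coupling partner | remark | time |
|---|---|---|---|---|
| alder | 0.095 M | 0.0945 M | run made earlier |  |
| ash | 0.032 M | 0.0945 M | run made earlier |  |
| east | 0.063 M | 0.0945 M |  | 30 min |
| south-west | 0.063 M | 0.252 M |  | 30 min |

| run | time / min | first product / % | substrate / % |
|---|---|---|---|
| alder | 0.833 | 4.5 | 89.9 |
| alder | 1.33 | 7.0 | 82.9 |
| alder | 2.50 | 8.3 | 69.5 |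
| alder | 4.00 | 12.2 | 57.3 |
| alder | 6.00 | 9.8 | 44.4 |
| alder | 10.0 | 9.4 | 29.1 |
| ash | 2.00 | 12.9 | 76.4 |
| ash | 4.00 | 13.2 | 58.4 |
| ash | 5.00 | 17.2 | 50.9 |
| ash | 8.00 | 17.8 | 35.5 |
| ash | 10.0 | 19.9 | 25.5 |

(scatter of a reading: 1 percentage point)



1. which of these holds the largest part of the substrate at the end of east (double product / triple product / first product / substrate)
2. which of these holds the largest part of the substrate at the end of south-west (double product / triple product / first product / substrate)
3. final first product in south-west, as a percentage of the substrate charged

Now read the alder run, which charges a larger share of substrate against its partner. Over its last two readings it loses substrate at a slower 0.106 min⁻¹. Take the loss as proportional to the partner, and count turnovers: the turnover rate read late in the alder run, scaled by a flask's partner charge over alder's and multiplied by its time, reckons the substrate lifetimes that flask gets.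

First use the ash rate for south-west:

N = 10.9

Treat that as the weak link: the ash rate comes from the flask with less substrate per partner, so it may run high. Reforge it with alder's slower rate, read late in that run:

south-west: N = 8.45, substrate left 0.0214%

east: N = 3.17, substrate left 4.21%

South-west gets more lifetimes than east, so commit to it being further along the chain, with less first product than east.

The forecast named double product for east and triple product for south-west, with 4% of first product there (1% to 9%), saying “triple product probably leads”.

The flasks give first product as the largest of the four in east, at 12.0%, with 3.05% of substrate left. South-west gives triple product as the largest of the four, at 38.2%, with 9.04% of first product and 0.0194% of substrate.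

    first product ⇌ isomer of the product (K = 1.30, k = 0.0130 s⁻¹)
    substrate + coupling partner → first product + released group (k = 0.0220 L mol⁻¹ s⁻¹)
    coupling partner + first product → double product + released group (k = 0.00920 L mol⁻¹ s⁻¹)
    substrate + first product → side product (k = 0.0930 L mol⁻¹ s⁻¹)
    coupling partner + double product → triple product + released group (k = 0.0160 L mol⁻¹ s⁻¹)

Take the neighbour flask, south-west's recipe with the partner cut to 0.10 M. At 0.106 min⁻¹ its count is 3.35, close to east's, so reckon 3.50% of substrate left. The neighbour flask holds 2.49%, and its first product stands at 12.3%, level with east's 12.0%. Its triple product is 6.16%, and side product holds 56.9%, against 33.7% in south-west.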